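**Retrosynthetic overview**

- The target is epimesquitol-(4β→6)-epioritin-4α-ol. The last C–C disconnection is the interflavan bond C4(upper)–C6(lower), made by silver-promoted Friedel–Crafts alkylation with a 4-benzylsulfanyl upper unit (3,4-trans by attack anti to the 3-benzyloxy group).
- Both all-cis (2R,3R,4R) flavan-3,4-diol units are traced back to achiral 3-benzyloxyflavones, a temporarily higher oxidation level that one enantioselective hydrogenation/hydride reduction per unit removes again.
- Each flavone is made in one operation from one common ortho-fluoroaryl α-benzyloxy ketone and an aroyl chloride: C-acylation forms C2–C3, intramolecular SNAr forms O1–C8a, and ring C closes onto the preformed ring A while ring B arrives with the acid chloride.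
- Enabling feature: C4 of ring C is bonded to C3 and, through C4a, sits ortho to C8a of ring A. As a ketone carbonyl it acidifies C3–H and activates the C8a–F bond, so one carbonyl serves both bond formations; fluorine leaves in the step itself.
- Ring order: rings A and B are bought as benzene rings; ring C of the upper unit (step 4), ring C of the lower unit (step 7), union of the halves (step 10), global debenzylation (step 12).

Key step: step 7

Assumption: the Weinreb amide, the benzoic acid and the benzoyl chloride used as starting materials are taken as commercial, and the (R,R)-ligand of steps 5 and 8 is assumed to deliver hydrogen to the face that leads to the (2R) series (otherwise its enantiomer is used).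

**Route**

Step 1
Reactants: 1 3-fluorocatechol; 2 benzyl bromide
Product: 3 1,2-bis(benzyloxy)-3-fluorobenzene
Conditions: BnBr (2.2 equiv in all), K2CO3 (3 equiv), DMF, 60 °C
Reagents that add atoms: benzyl bromide (the second equivalent of 2), BrCc1ccccc1
Why: Double Williamson etherification (SN2 of the two phenoxides on two equivalents of benzyl bromide); benzyl ethers are chosen because they should survive all later steps and fall together in the last one.

Step 2
Reactants: 3 1,2-bis(benzyloxy)-3-fluorobenzene; 4 2-(benzyloxy)-N-methoxy-N-methylacetamide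
Product: 6 2-(benzyloxy)-1-[3,4-bis(benzyloxy)-2-fluorophenyl]ethan-1-one, via aryllithium 5 (not isolated)
Conditions: n-BuLi, THF, −78 °C; then 4, −78 °C → 0 °C; aq. NH4Cl
Reagents that add atoms: none
Why: Fluorine-directed ortho-lithiation (the C–H next to fluorine is the most acidic ring position, and at −78 °C neither LiF loss to the aryne nor benzylic deprotonation should compete) followed by Weinreb ketone synthesis, whose chelated tetrahedral adduct prevents over-addition.

Step 3
Reactants: 7 3,4-bis(benzyloxy)benzoic acid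
Product: 8 3,4-bis(benzyloxy)benzoyl chloride
Conditions: (COCl)2, DMF (cat.), CH2Cl2, 0 °C → rt
Reagents that add atoms: oxalyl chloride, ClC(=O)C(=O)Cl
Why: Standard acid chloride formation with oxalyl chloride under DMF (chloroiminium) catalysis, to which benzyl ethers are inert.

Step 4
Reactants: 6 2-(benzyloxy)-1-[3,4-bis(benzyloxy)-2-fluorophenyl]ethan-1-one; 8 3,4-bis(benzyloxy)benzoyl chloride
Product: 10 3,7,8-tris(benzyloxy)-2-[3,4-bis(benzyloxy)phenyl]-4H-chromen-4-one, via 1,3-diketone 9 (not isolated)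
Conditions: LiN(SiMe3)2 (2.2 equiv), THF, −78 °C; 8, −78 °C → rt; then DMF, 80 °C
Reagents that add atoms: none
Why: The same one-pot Claisen-type C-acylation/intramolecular SNAr O-arylation as in step 7 (a known chromone and flavone synthesis from ortho-fluorophenyl ketones) should close ring C of the upper unit at the achiral flavonol oxidation level, so no stereocentre is formed.

Step 5
Reactants: 10 3,7,8-tris(benzyloxy)-2-[3,4-bis(benzyloxy)phenyl]-4H-chromen-4-one
Product: 12 (2R,3R,4R)-3,7,8-tris(benzyloxy)-2-[3,4-bis(benzyloxy)phenyl]chroman-4-ol, via cis-flavanone 11 (not isolated)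
Conditions: Ru(cod)(2-methylallyl)2 (5 mol%), 1,3-bis[(R)-1-(1-naphthyl)ethyl]imidazolinium tetrafluoroborate (10 mol%), KOtBu (10 mol%, no excess over the imidazolinium salt), H2 (100 bar), toluene, 25 °C; then LiBH(s-Bu)3, THF, −78 °C
Reagents that add atoms: none
Why: Proposed new method: a chiral ruthenium–NHC hydride is expected to add H2 syn to one enantioface of the tetrasubstituted, push–pull C2=C3 bond of the 3-alkoxy-4-pyranone (C2 and C3 are set together as the 2,3-cis pair, their absolute sense by the ligand), and LiBH(s-Bu)3 then attacks the C4 carbonyl of 11 anti to the pseudo-axial 3-benzyloxy group (Felkin-type control by C3, giving the 3,4-cis alcohol); the closest known reaction type is the ruthenium–NHC-catalysed asymmetric hydrogenation of flavones and chromones to flavanones and cis-flavan-4-ols, not yet shown for 3-alkoxyflavones, and the all-cis sense is that of the classical heterogeneous hydrogenation of flavonols to 2,3-cis-3,4-cis-flavan-3,4-diols.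

Step 6
Reactants: 12 (2R,3R,4R)-3,7,8-tris(benzyloxy)-2-[3,4-bis(benzyloxy)phenyl]chroman-4-ol
Product: 13 (2R,3S,4S)-3,7,8-tris(benzyloxy)-2-[3,4-bis(benzyloxy)phenyl]-4-(benzylsulfanyl)chromane
Conditions: BnSH, BF3·OEt2 (cat.), CH2Cl2, −30 °C
Reagents that add atoms: phenylmethanethiol, SCc1ccccc1
Why: Lewis-acid-catalysed SN1 thiolysis of the flavan-4-ol through its O1- and O7-stabilised C4 cation, the thiol entering anti to the 3-benzyloxy group (3,4-trans), should give a thioether that a thiophilic promoter alone can ionise later.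

Step 7
Reactants: 6 2-(benzyloxy)-1-[3,4-bis(benzyloxy)-2-fluorophenyl]ethan-1-one; 14 4-(benzyloxy)benzoyl chloride
Product: 16 3,7,8-tris(benzyloxy)-2-[4-(benzyloxy)phenyl]-4H-chromen-4-one, via 1,3-diketone 15 (not isolated)
Conditions: LiN(SiMe3)2 (2.2 equiv), THF, −78 °C; 14, −78 °C → rt; then DMF, 80 °C
Reagents that add atoms: none
Why: LiN(SiMe3)2 converts 6 into its lithium enolate, whose C3 is acylated by 14 (Claisen-type C-acylation, new C2–C3 bond; any O-acylated enol ester is re-equilibrated by the excess base to the same chelated β-diketonate 15), and on heating in DMF the enolate oxygen of the ring B carbonyl adds to C8a and fluoride leaves (addition–elimination, new O1–C8a bond). The closest known reaction type is the C-acylation/intramolecular SNAr O-arylation of ortho-halophenyl ketones to chromones and flavones, a Baker–Venkataraman-type diketone formation in which ring closure takes place at the aryl halide instead of at a phenol. Ring C is closed in the 6-exo-trig mode at the aromatic carbon C8a through a Meisenheimer adduct that the ortho C4 carbonyl group stabilises. No stereocentre is formed, since C2 and C3 arrive as sp2 carbons of the 4-pyranone; their configurations are set in step 8. The step needs C- over O-acylation, secured by the second equivalent of base that drains every acylation product into the diketonate, and O-arylation at the right site, secured by the substrate because only the ring B carbonyl oxygen reaches C8a in a six-membered transition state and because C8a–F is the only carbon–halogen bond and lies ortho to the ketone.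

Step 8
Reactants: 16 3,7,8-tris(benzyloxy)-2-[4-(benzyloxy)phenyl]-4H-chromen-4-one
Product: 18 (2R,3R,4R)-3,7,8-tris(benzyloxy)-2-[4-(benzyloxy)phenyl]chroman-4-ol, via cis-flavanone 17 (not isolated)
Conditions: Ru(cod)(2-methylallyl)2 (5 mol%), 1,3-bis[(R)-1-(1-naphthyl)ethyl]imidazolinium tetrafluoroborate (10 mol%), KOtBu (10 mol%, no excess over the imidazolinium salt), H2 (100 bar), toluene, 25 °C; then LiBH(s-Bu)3, THF, −78 °C
Reagents that add atoms: none
Why: Proposed new method: as in step 5, syn addition of H2 by the chiral ruthenium–NHC hydride to one enantioface of the tetrasubstituted C2=C3 bond should set C2 and C3 as the 2,3-cis pair (ligand control), and hydride attack of LiBH(s-Bu)3 on 17 anti to the pseudo-axial 3-benzyloxy group should set C4 as the 3,4-cis alcohol (control by C3); the closest known reaction type is the ruthenium–NHC-catalysed asymmetric hydrogenation of flavones and chromones, not yet shown for 3-alkoxyflavones, and the all-cis sense is that of the classical hydrogenation of flavonols to 2,3-cis-3,4-cis-flavan-3,4-diols.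

Step 9
Reactants: 18 (2R,3R,4R)-3,7,8-tris(benzyloxy)-2-[4-(benzyloxy)phenyl]chroman-4-ol
Product: 19 (2R,3S,4R)-3,7,8-tris(benzyloxy)-2-[4-(benzyloxy)phenyl]chroman-4-yl acetate
Conditions: Ac2O, pyridine, DMAP (cat.), CH2Cl2, rt
Reagents that add atoms: acetic anhydride, CC(=O)OC(C)=O
Why: DMAP-catalysed O-acylation with retention at C4 (the descriptor at C3 changes by priority only); the acetate should block both O-alkylation and ionisation at the lower C4 during the coupling.

Step 10
Reactants: 13 (2R,3S,4S)-3,7,8-tris(benzyloxy)-2-[3,4-bis(benzyloxy)phenyl]-4-(benzylsulfanyl)chromane; 19 (2R,3S,4R)-3,7,8-tris(benzyloxy)-2-[4-(benzyloxy)phenyl]chroman-4-yl acetate (3 equiv)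
Product: 20 nona-O-benzyl epimesquitol-(4β→6)-epioritin-4α-ol 4-O-acetate
Conditions: AgBF4, 2,6-di-tert-butyl-4-methylpyridine, THF, 0 °C
Reagents that add atoms: none
Why: AgBF4 abstracts the benzylsulfanyl group (thiophilic activation) to give the O1/O7-stabilised flavan-4-yl cation of the upper unit, which C6 of 19 (para to O1 and ortho to the 7-benzyloxy group, the only doubly activated ring position) should attack anti to the pseudo-axial 3-benzyloxy group, so that the interflavan bond is formed 3,4-trans (4β) in a Friedel–Crafts alkylation of the type known for 4-benzylsulfanylflavan-3-ols, while excess 19 suppresses self-condensation and the hindered pyridine keeps the acetate of 19 from ionising.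

Step 11
Reactants: 20 nona-O-benzyl epimesquitol-(4β→6)-epioritin-4α-ol 4-O-acetate
Product: 21 nona-O-benzyl epimesquitol-(4β→6)-epioritin-4α-ol
Conditions: K2CO3 (cat.), MeOH/THF, rt
Reagents that add atoms: none
Why: Base-catalysed transesterification (methanolysis) cleaves the benzylic acetate at the acyl carbon, so the lower C4 keeps its configuration and no benzyl ether is touched.

Step 12
Reactants: 21 nona-O-benzyl epimesquitol-(4β→6)-epioritin-4α-ol
Product: 22 epimesquitol-(4β→6)-epioritin-4α-ol (target)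
Conditions: H2 (1 bar), Pd(OH)2/C, THF/MeOH, rt
Reagents that add atoms: none
Why: Hydrogenolysis of the nine benzyl ethers (seven aryl, two alkyl) under neutral conditions, in which the C4–OH, the two C2–O1 bonds and the diarylmethine are expected to persist as in the debenzylation of benzylated proanthocyanidins; no stereocentre is touched.

**Compound list**

1 | 3-fluorocatechol (3-fluorobenzene-1,2-diol) | Oc1cccc(F)c1O | starting material
2 | benzyl bromide | BrCc1ccccc1 | starting material
3 | 1,2-bis(benzyloxy)-3-fluorobenzene | Fc1cccc(OCc2ccccc2)c1OCc1ccccc1 | intermediate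
4 | 2-(benzyloxy)-N-methoxy-N-methylacetamide | CON(C)C(=O)COCc1ccccc1 | starting material
5 | [3,4-bis(benzyloxy)-2-fluorophenyl]lithium (formed in the flask) | [Li]c1ccc(OCc2ccccc2)c(OCc2ccccc2)c1F | intermediate
6 | 2-(benzyloxy)-1-[3,4-bis(benzyloxy)-2-fluorophenyl]ethan-1-one | O=C(COCc1ccccc1)c1ccc(OCc2ccccc2)c(OCc2ccccc2)c1F | intermediate
7 | 3,4-bis(benzyloxy)benzoic acid | OC(=O)c1ccc(OCc2ccccc2)c(OCc2ccccc2)c1 | starting material
8 | 3,4-bis(benzyloxy)benzoyl chloride | ClC(=O)c1ccc(OCc2ccccc2)c(OCc2ccccc2)c1 | intermediate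
9 | 2-(benzyloxy)-1-[3,4-bis(benzyloxy)-2-fluorophenyl]-3-[3,4-bis(benzyloxy)phenyl]propane-1,3-dione (formed in the flask as its lithium enolate) | O=C(c1ccc(OCc2ccccc2)c(OCc2ccccc2)c1F)C(OCc1ccccc1)C(=O)c1ccc(OCc2ccccc2)c(OCc2ccccc2)c1 | intermediate
10 | 3,7,8-tris(benzyloxy)-2-[3,4-bis(benzyloxy)phenyl]-4H-chromen-4-one | O=c1c(OCc2ccccc2)c(-c2ccc(OCc3ccccc3)c(OCc3ccccc3)c2)oc2c(OCc3ccccc3)c(OCc3ccccc3)ccc12 | intermediate
11 | (2R,3S)-3,7,8-tris(benzyloxy)-2-[3,4-bis(benzyloxy)phenyl]chroman-4-one, 2,3-cis (formed in the flask) | O(Cc4ccccc4)c1ccc([C@H]2Oc3c(ccc(OCc4ccccc4)c3OCc4ccccc4)C(=O)[C@H]2OCc4ccccc4)cc1OCc4ccccc4 | intermediate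
12 | (2R,3R,4R)-3,7,8-tris(benzyloxy)-2-[3,4-bis(benzyloxy)phenyl]chroman-4-ol, 2,3-cis-3,4-cis | O(Cc4ccccc4)c1ccc([C@H]2Oc3c(ccc(OCc4ccccc4)c3OCc4ccccc4)[C@@H](O)[C@H]2OCc4ccccc4)cc1OCc4ccccc4 | intermediate
13 | (2R,3S,4S)-3,7,8-tris(benzyloxy)-2-[3,4-bis(benzyloxy)phenyl]-4-(benzylsulfanyl)chromane, 2,3-cis-3,4-trans | O(Cc4ccccc4)c1ccc([C@H]2Oc3c(ccc(OCc4ccccc4)c3OCc4ccccc4)[C@H](SCc4ccccc4)[C@H]2OCc4ccccc4)cc1OCc4ccccc4 | intermediate
14 | 4-(benzyloxy)benzoyl chloride | ClC(=O)c1ccc(OCc2ccccc2)cc1 | starting material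
15 | 2-(benzyloxy)-1-[3,4-bis(benzyloxy)-2-fluorophenyl]-3-[4-(benzyloxy)phenyl]propane-1,3-dione (formed in the flask as its lithium enolate) | O=C(c1ccc(OCc2ccccc2)c(OCc2ccccc2)c1F)C(OCc1ccccc1)C(=O)c1ccc(OCc2ccccc2)cc1 | intermediate
16 | 3,7,8-tris(benzyloxy)-2-[4-(benzyloxy)phenyl]-4H-chromen-4-one | O=c1c(OCc2ccccc2)c(-c2ccc(OCc3ccccc3)cc2)oc2c(OCc3ccccc3)c(OCc3ccccc3)ccc12 | intermediate
17 | (2R,3S)-3,7,8-tris(benzyloxy)-2-[4-(benzyloxy)phenyl]chroman-4-one, 2,3-cis (formed in the flask) | O(Cc4ccccc4)c1ccc([C@H]2Oc3c(ccc(OCc4ccccc4)c3OCc4ccccc4)C(=O)[C@H]2OCc4ccccc4)cc1 | intermediate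
18 | (2R,3R,4R)-3,7,8-tris(benzyloxy)-2-[4-(benzyloxy)phenyl]chroman-4-ol, 2,3-cis-3,4-cis | O(Cc4ccccc4)c1ccc([C@H]2Oc3c(ccc(OCc4ccccc4)c3OCc4ccccc4)[C@@H](O)[C@H]2OCc4ccccc4)cc1 | intermediate
19 | (2R,3S,4R)-3,7,8-tris(benzyloxy)-2-[4-(benzyloxy)phenyl]chroman-4-yl acetate, 2,3-cis-3,4-cis | O(Cc4ccccc4)c1ccc([C@H]2Oc3c(ccc(OCc4ccccc4)c3OCc4ccccc4)[C@@H](OC(C)=O)[C@H]2OCc4ccccc4)cc1 | intermediate
20 | nona-O-benzyl epimesquitol-(4β→6)-epioritin-4α-ol 4-O-acetate: upper unit 2,3-cis-3,4-trans, bonded through C4 (β) to C6 of the all-cis lower unit, whose 4-OH is acetylated | O(Cc6ccccc6)c1ccc([C@H]2Oc3c(cc([C@H]4c5ccc(OCc6ccccc6)c(OCc6ccccc6)c5O[C@H](c5ccc(OCc6ccccc6)c(OCc6ccccc6)c5)[C@@H]4OCc6ccccc6)c(OCc6ccccc6)c3OCc6ccccc6)[C@@H](OC(C)=O)[C@H]2OCc6ccccc6)cc1 | intermediate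
21 | nona-O-benzyl epimesquitol-(4β→6)-epioritin-4α-ol (as 20, lower 4-OH free) | O(Cc6ccccc6)c1ccc([C@H]2Oc3c(cc([C@H]4c5ccc(OCc6ccccc6)c(OCc6ccccc6)c5O[C@H](c5ccc(OCc6ccccc6)c(OCc6ccccc6)c5)[C@@H]4OCc6ccccc6)c(OCc6ccccc6)c3OCc6ccccc6)[C@@H](O)[C@H]2OCc6ccccc6)cc1 | intermediate
22 | epimesquitol-(4β→6)-epioritin-4α-ol, (2R,3R,4S)-2-(3,4-dihydroxyphenyl)-4-[(2R,3R,4R)-3,4,7,8-tetrahydroxy-2-(4-hydroxyphenyl)chroman-6-yl]chromane-3,7,8-triol | Oc1ccc([C@H]2Oc3c(cc([C@H]4c5ccc(O)c(O)c5O[C@H](c5ccc(O)c(O)c5)[C@@H]4O)c(O)c3O)[C@@H](O)[C@H]2O)cc1 | target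

**Totals**

Total step count: 12.
Longest linear sequence: 8 steps (1, 2, 7, 8, 9, 10, 11, 12; the upper branch 1, 2, 4, 5, 6, 10, 11, 12 is equally long).

**Steps most likely to fail**

Step 8. The hydrogenation may not turn over at the tetrasubstituted C2=C3 bond, may discriminate the enantiofaces poorly, or the cis-flavanone may epimerise at C3 before the hydride reduction. The fallback sets out from 16 and comes back at 18. Hydrogenation of 16 over PtO2 (H2, EtOAc), the classical route from flavonols to 2,3-cis-3,4-cis-flavan-3,4-diols, should give the racemic all-cis alcohol, that is 18 together with its enantiomer (2S,3S,4S)-3,7,8-tris(benzyloxy)-2-[4-(benzyloxy)phenyl]chroman-4-ol F4. Esterification with (S)-2-methoxy-2-phenylacetic acid (DCC, DMAP) should give the diastereomeric esters (2R,3S,4R)-3,7,8-tris(benzyloxy)-2-[4-(benzyloxy)phenyl]chroman-4-yl (S)-2-methoxy-2-phenylacetate F5 and (2S,3R,4S)-3,7,8-tris(benzyloxy)-2-[4-(benzyloxy)phenyl]chroman-4-yl (S)-2-methoxy-2-phenylacetate F6, which are separated on silica. Methanolysis of F5 (K2CO3, MeOH) returns 18.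

Step 5. The same processes threaten the upper unit. The fallback sets out from 10 and comes back at 12. PtO2-catalysed all-cis hydrogenation of 10 should give 12 together with its enantiomer (2S,3S,4S)-3,7,8-tris(benzyloxy)-2-[3,4-bis(benzyloxy)phenyl]chroman-4-ol F1. Esterification with (S)-2-methoxy-2-phenylacetic acid should give (2R,3S,4R)-3,7,8-tris(benzyloxy)-2-[3,4-bis(benzyloxy)phenyl]chroman-4-yl (S)-2-methoxy-2-phenylacetate F2 and (2S,3R,4S)-3,7,8-tris(benzyloxy)-2-[3,4-bis(benzyloxy)phenyl]chroman-4-yl (S)-2-methoxy-2-phenylacetate F3. After separation, methanolysis of F2 returns 12.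

Step 10. The upper cation may self-condense through its own ring A, and C-alkylation by the benzylated, only moderately nucleophilic pyrogallol-type ring A of 19 may be too slow. The fallback sets out from 12 and 18 and comes back at 22. Hydrogenolysis (H2, Pd(OH)2/C) of 12 should give melacacidin F7, and of 18 teracacidin F8. Thiolysis of F7 (BnSH, AcOH) should give 4β-benzylsulfanylepimesquitol F9. AgBF4 in THF at 0 °C then couples F9 with an excess of F8, whose free 7-OH makes C6 far more nucleophilic than in 19, to give 22 directly, following the thiophilic coupling known for free phenolic flavan-3-ols.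

**Further compounds**

F1 | step 5 | (2S,3S,4S)-3,7,8-tris(benzyloxy)-2-[3,4-bis(benzyloxy)phenyl]chroman-4-ol | O(Cc4ccccc4)c1ccc([C@@H]2Oc3c(ccc(OCc4ccccc4)c3OCc4ccccc4)[C@H](O)[C@@H]2OCc4ccccc4)cc1OCc4ccccc4
F2 | step 5 | (2R,3S,4R)-3,7,8-tris(benzyloxy)-2-[3,4-bis(benzyloxy)phenyl]chroman-4-yl (S)-2-methoxy-2-phenylacetate | O(Cc4ccccc4)c1ccc([C@H]2Oc3c(ccc(OCc4ccccc4)c3OCc4ccccc4)[C@@H](OC(=O)[C@@H](OC)c4ccccc4)[C@H]2OCc4ccccc4)cc1OCc4ccccc4
F3 | step 5 | (2S,3R,4S)-3,7,8-tris(benzyloxy)-2-[3,4-bis(benzyloxy)phenyl]chroman-4-yl (S)-2-methoxy-2-phenylacetate | O(Cc4ccccc4)c1ccc([C@@H]2Oc3c(ccc(OCc4ccccc4)c3OCc4ccccc4)[C@H](OC(=O)[C@@H](OC)c4ccccc4)[C@@H]2OCc4ccccc4)cc1OCc4ccccc4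
F4 | step 8 | (2S,3S,4S)-3,7,8-tris(benzyloxy)-2-[4-(benzyloxy)phenyl]chroman-4-ol | O(Cc4ccccc4)c1ccc([C@@H]2Oc3c(ccc(OCc4ccccc4)c3OCc4ccccc4)[C@H](O)[C@@H]2OCc4ccccc4)cc1
F5 | step 8 | (2R,3S,4R)-3,7,8-tris(benzyloxy)-2-[4-(benzyloxy)phenyl]chroman-4-yl (S)-2-methoxy-2-phenylacetate | O(Cc4ccccc4)c1ccc([C@H]2Oc3c(ccc(OCc4ccccc4)c3OCc4ccccc4)[C@@H](OC(=O)[C@@H](OC)c4ccccc4)[C@H]2OCc4ccccc4)cc1
F6 | step 8 | (2S,3R,4S)-3,7,8-tris(benzyloxy)-2-[4-(benzyloxy)phenyl]chroman-4-yl (S)-2-methoxy-2-phenylacetate | O(Cc4ccccc4)c1ccc([C@@H]2Oc3c(ccc(OCc4ccccc4)c3OCc4ccccc4)[C@H](OC(=O)[C@@H](OC)c4ccccc4)[C@@H]2OCc4ccccc4)cc1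
F7 | step 10 | melacacidin, (2R,3R,4R)-2-(3,4-dihydroxyphenyl)chromane-3,4,7,8-tetrol | Oc1ccc([C@H]2Oc3c(ccc(O)c3O)[C@@H](O)[C@H]2O)cc1O
F8 | step 10 | teracacidin, (2R,3R,4R)-2-(4-hydroxyphenyl)chromane-3,4,7,8-tetrol | Oc1ccc([C@H]2Oc3c(ccc(O)c3O)[C@@H](O)[C@H]2O)cc1
F9 | step 10 | 4β-benzylsulfanylepimesquitol, (2R,3S,4S)-4-(benzylsulfanyl)-2-(3,4-dihydroxyphenyl)chromane-3,7,8-triol | Oc1ccc([C@H]2Oc3c(ccc(O)c3O)[C@H](SCc3ccccc3)[C@H]2O)cc1O
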